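**Strategy.** Ring A (the cyclohexenone; 2-oxaspiro[4.5]decane numbering) is disconnected at both ends of its cis C7=C8 unit, that is at C6(=O)–C7 and C8–C9(O). C6 and C9 sit 1,4 to each other across the ring, so removing C7=C8 as acetylene leaves a spiro-cyclobutanone in which C6 and C9 are directly bonded. The key step, a nickel-catalysed insertion of acetylene into that C6–C9 bond, should form both bonds and ring A in one operation with retention at C9. The precursor is a 2-silyloxycyclobutanone spiro-fused to lactone ring B, made by a ketene–enol ether cycloaddition in which the lactone carbinol centre C1 sets the spiro centre C5.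

Key step: step 9

Remark: the given SMILES corresponds to (1R,5R,9S) and is taken to be the dextrorotatory natural enantiomer; cyclobutane intermediates are numbered as 6-oxaspiro[3.4]octanes (C1 ketone, C4 spiro carbon, C5 carbinol carbon), and compounds 1, 4, 5, 10, 19 and 23 are taken as commercial.

Step 1
Reactants: 1 pent-1-en-4-yne
Product: 2 (2E)-3-methylhexa-2,5-dien-1-ol
Conditions: AlMe3, Cp2ZrCl2 (0.25 equiv), CH2Cl2, 0 °C to rt; n-BuLi, THF, −78 °C; (CH2O)n, rt; aq. HCl
Reagents that add atoms: trimethylaluminium, C[Al](C)C; paraformaldehyde (as formaldehyde), C=O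
Why: Zirconium-catalysed syn-carboalumination (Negishi) should add methyl and aluminium across the terminal alkyne only, and hydroxymethylation of the derived alanate with retention fixes the E geometry of the trisubstituted alkene.

Step 2
Reactants: 2 (2E)-3-methylhexa-2,5-dien-1-ol
Product: 3 (2E)-3-methylhexa-2,5-dienal
Conditions: MnO2, CH2Cl2, rt
Reagents that add atoms: none
Why: MnO2 oxidises the allylic alcohol under neutral conditions (allylic oxidation) that should leave the skipped diene unisomerised.

Step 3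
Reactants: 4 (4S)-4-benzyl-1,3-oxazolidin-2-one; 5 methyl 4-chloro-4-oxobutanoate
Product: 6 (4S)-4-benzyl-3-(4-methoxy-4-oxobutanoyl)-1,3-oxazolidin-2-one
Conditions: n-BuLi, THF, −78 °C; then 5, −78 to 0 °C
Reagents that add atoms: none
Why: N-Acylation of the lithiated oxazolidinone with the acid chloride is the standard entry to the Evans imide.

Step 4
Reactants: 6 (4S)-4-benzyl-3-(4-methoxy-4-oxobutanoyl)-1,3-oxazolidin-2-one; 3 (2E)-3-methylhexa-2,5-dienal
Product: 8 (4S)-4-benzyl-3-{[(2R,3S)-2-[(1E)-2-methylpenta-1,4-dien-1-yl]-5-oxooxolan-3-yl]carbonyl}-1,3-oxazolidin-2-one, via aldol adduct 7 (not isolated)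
Conditions: Bu2BOTf, Et3N, CH2Cl2, −78 to 0 °C; 3, −78 to 0 °C; pH 7 buffer, MeOH, H2O2; then PPTS (cat.), CH2Cl2, rt
Reagents that add atoms: none
Why: The Z-boron enolate of the imide should add to the enal through a closed chair transition state (Evans syn aldol), the (4S)-benzyl auxiliary setting the (R)-carbinol centre that becomes C1 of the target, and the γ-hydroxy ester then closes to the five-membered lactone.

Step 5
Reactants: 8 the lactone imide of step 4
Product: 9 (2R,3S)-2-[(1E)-2-methylpenta-1,4-dien-1-yl]-5-oxooxolane-3-carboxylic acid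
Conditions: LiOH, H2O2, THF/H2O, 0 °C; Na2SO3; aq. HCl
Reagents that add atoms: hydrogen peroxide (as lithium hydroperoxide), OO
Why: Lithium hydroperoxide attacks the exocyclic imide carbonyl selectively (standard auxiliary cleavage) and acidification re-closes any opened lactone, while the configuration next to the acid is irrelevant because that carbon becomes sp2 in step 6.

Step 6
Reactants: 9 (2R,3S)-2-[(1E)-2-methylpenta-1,4-dien-1-yl]-5-oxooxolane-3-carboxylic acid; 10 ethyl vinyl ether
Product: 14 (4S,5R)-5-[(1E)-2-methylpenta-1,4-dien-1-yl]-6-oxaspiro[3.4]oct-2-ene-1,7-dione, via acid chloride 11 (not isolated), via ketene 12 (not isolated), via 3-ethoxycyclobutanone 13 (not isolated)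
Conditions: (COCl)2, DMF (cat.), CH2Cl2, 0 °C to rt; evaporate; 10 (as solvent), Et3N (slow addition), 50 °C, sealed vessel; evaporate; DBU, CH2Cl2, 0 °C to rt
Reagents that add atoms: none
Why: Dehydrochlorination gives a disubstituted ketene that should undergo the classical regioselective [2+2] cycloaddition with the enol ether (carbonyl carbon to CH2, α-carbon to the ethoxy-bearing carbon), the new bond at the α-carbon forming anti to the dienyl group on the neighbouring lactone carbon and so setting the spiro centre, before E1cB loss of ethanol gives the cyclobutenone.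

Step 7
Reactants: 14 the spiro-cyclobutenone of step 6
Product: 16 (4R,5R)-5-[(1E)-2-methylpenta-1,4-dien-1-yl]-6-oxaspiro[3.4]octane-1,7-dione, via silyl enol ether 15 (not isolated)
Conditions: [(Ph3P)CuH]6 (5 mol %), PhMe2SiH, toluene, rt; then 1 M HCl, THF
Reagents that add atoms: none
Why: Copper hydride should add to the strained enone in 1,4-fashion only (conjugate hydrosilylation), leaving the lactone and the isolated alkenes untouched, and the silyl enol ether is hydrolysed on work-up.

Step 8
Reactants: 16 the spiro-cyclobutanone of step 7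
Product: 18 (2R,4R,5R)-5-[(1E)-2-methylpenta-1,4-dien-1-yl]-2-[(triethylsilyl)oxy]-6-oxaspiro[3.4]octane-1,7-dione, via α-hydroxy ketone 17 (not isolated)
Conditions: KN(SiMe3)2, THF, −78 °C; 2-(phenylsulfonyl)-3-phenyloxaziridine; then Et3SiCl, −78 to 0 °C
Reagents that add atoms: 2-(phenylsulfonyl)-3-phenyloxaziridine, O=S(=O)(c1ccccc1)N1OC1c1ccccc1; chlorotriethylsilane, CC[Si](Cl)(CC)CC
Why: Only C2 can enolise, and the potassium enolate should be hydroxylated (Davis oxidation) on the face away from the carbinol carbon C5 and its dienyl group, which overhangs the C1–C2 edge, giving the (2R) centre with oxygen trans to C5 before the alkoxide is silylated in the same flask.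

Step 9
Reactants: 18 the 2-silyloxy spiro-cyclobutanone of step 8; 19 acetylene
Product: 20 (1R,5R,9R)-1-[(1E)-2-methylpenta-1,4-dien-1-yl]-9-[(triethylsilyl)oxy]-2-oxaspiro[4.5]dec-7-ene-3,6-dione
Conditions: Ni(cod)2 (10 mol %), PCy3 (20 mol %), toluene, 80 °C, 19 fed slowly as a dilute stream in argon
Reagents that add atoms: none
Why: Proposed new method: zerovalent nickel should couple the strained C1 carbonyl of 18 with acetylene by oxidative cyclisation to a spiro oxanickelacyclopentene (this creates the C6–C7 bond of 20), after which β-carbon elimination opens the four-membered ring at the C1–C2 bond and C(sp2)–C(sp3) reductive elimination from the seven-membered nickelacycle creates the C8–C9 bond and returns the catalyst. The closest known reaction type is the nickel-catalysed intermolecular insertion of internal alkynes into 3-substituted cyclobutanones (formal [4+2] annulation); acetylene itself and a 2-silyloxy-4,4-disubstituted cyclobutanone have not been shown. Ring A is closed by this formal [4+2] two-carbon ring expansion (four-membered ketone to cyclohexenone through a nickelacycloheptenone), which can only place the new alkene cis inside the ring. No stereocentre is created: C2 of 18 becomes C9 of 20 with retention because both β-carbon elimination and reductive elimination keep the configuration at carbon, and C4 and C5 of 18 (C5 and C1 of 20) are not touched. The step needs cleavage of C1–C2 rather than C1–C4, which the quaternary spiro carbon should secure by disfavouring a tertiary alkylnickel, and it needs 1:1 uptake of acetylene without oligomerisation or double insertion and without ionisation of the allylic lactone, for which a slow acetylene feed, the bulky PCy3 ligand and the stronger binding of acetylene than of the hindered trisubstituted alkene are relied on.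

Step 10
Reactants: 20 the silyl ether of step 9
Product: 21 (1R,5R,9R)-9-hydroxy-1-[(1E)-2-methylpenta-1,4-dien-1-yl]-2-oxaspiro[4.5]dec-7-ene-3,6-dione
Conditions: HF·pyridine, THF, 0 °C
Reagents that add atoms: none
Why: Fluoride cleaves the triethylsilyl ether (desilylation) without touching the lactone, the enone or the alkenes.

Step 11
Reactants: 21 the allylic alcohol of step 10
Product: 22 (1R,5R,9S)-1-[(1E)-2-methylpenta-1,4-dien-1-yl]-3,6-dioxo-2-oxaspiro[4.5]dec-7-en-9-yl acetate
Conditions: PPh3, DIAD, AcOH, THF, 0 °C to rt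
Reagents that add atoms: acetic acid, CC(=O)O
Why: Mitsunobu esterification should proceed by SN2 displacement of the oxyphosphonium ion, inverting C9 to the (S) configuration of the target, in which the acetoxy group is cis to C1 across ring A.

Step 12
Reactants: 22 the acetate of step 11; 23 2-methylbut-3-en-2-ol
Product: 24 the target, (1R,5R,9S)-1-[(1E,4E)-6-hydroxy-2,6-dimethylhepta-1,4-dien-1-yl]-3,6-dioxo-2-oxaspiro[4.5]dec-7-en-9-yl acetate
Conditions: 23 (excess), second-generation Grubbs catalyst RuCl2(=CHPh)(PCy3)(H2IMes) (5 mol %), CH2Cl2, 40 °C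
Reagents that add atoms: none
Why: Cross-metathesis of the monosubstituted terminal alkene with the hindered tertiary allylic alcohol, which is slow to homodimerise, should be E-selective, while the trisubstituted alkene and the ring enone are not engaged by the ruthenium carbene.

**Compound list**

1 | pent-1-en-4-yne | C#CCC=C | starting material
2 | (2E)-3-methylhexa-2,5-dien-1-ol | OC/C=C(\C)CC=C | intermediate
3 | (2E)-3-methylhexa-2,5-dienal | O=C/C=C(\C)CC=C | intermediate
4 | (4S)-4-benzyl-1,3-oxazolidin-2-one | O=C1OC[C@H](Cc2ccccc2)N1 | starting material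
5 | methyl 4-chloro-4-oxobutanoate | COC(=O)CCC(Cl)=O | starting material
6 | (4S)-4-benzyl-3-(4-methoxy-4-oxobutanoyl)-1,3-oxazolidin-2-one | O=C1OC[C@H](Cc2ccccc2)N1C(=O)CCC(=O)OC | intermediate
7 | (4S)-4-benzyl-3-[(2S,3R,4E)-3-hydroxy-2-(2-methoxy-2-oxoethyl)-5-methylocta-4,7-dienoyl]-1,3-oxazolidin-2-one (syn aldol adduct) | O=C1OC[C@H](Cc2ccccc2)N1C(=O)[C@@H](CC(=O)OC)[C@H](O)/C=C(\C)CC=C | intermediate
8 | (4S)-4-benzyl-3-{[(2R,3S)-2-[(1E)-2-methylpenta-1,4-dien-1-yl]-5-oxooxolan-3-yl]carbonyl}-1,3-oxazolidin-2-one (trans lactone) | O=C1OC[C@H](Cc2ccccc2)N1C(=O)[C@H]1CC(=O)O[C@@H]1/C=C(\C)CC=C | intermediate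
9 | (2R,3S)-2-[(1E)-2-methylpenta-1,4-dien-1-yl]-5-oxooxolane-3-carboxylic acid | OC(=O)[C@H]1CC(=O)O[C@@H]1/C=C(\C)CC=C | intermediate
10 | ethyl vinyl ether | C=COCC | starting material
11 | (2R,3S)-2-[(1E)-2-methylpenta-1,4-dien-1-yl]-5-oxooxolane-3-carbonyl chloride | ClC(=O)[C@H]1CC(=O)O[C@@H]1/C=C(\C)CC=C | intermediate
12 | (5R)-5-[(1E)-2-methylpenta-1,4-dien-1-yl]-4-(oxomethylidene)oxolan-2-one (ketene) | O=C=C1CC(=O)O[C@@H]1/C=C(\C)CC=C | intermediate
13 | (4S,5R)-3-ethoxy-5-[(1E)-2-methylpenta-1,4-dien-1-yl]-6-oxaspiro[3.4]octane-1,7-dione (both C3 epimers) | O=C1CC(OCC)[C@]12CC(=O)O[C@@H]2/C=C(\C)CC=C | intermediate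
14 | (4S,5R)-5-[(1E)-2-methylpenta-1,4-dien-1-yl]-6-oxaspiro[3.4]oct-2-ene-1,7-dione | O=C1C=C[C@]12CC(=O)O[C@@H]2/C=C(\C)CC=C | intermediate
15 | (4R,5R)-1-{[dimethyl(phenyl)silyl]oxy}-5-[(1E)-2-methylpenta-1,4-dien-1-yl]-6-oxaspiro[3.4]oct-1-en-7-one | C[Si](C)(c3ccccc3)OC1=CC[C@]12CC(=O)O[C@@H]2/C=C(\C)CC=C | intermediate
16 | (4R,5R)-5-[(1E)-2-methylpenta-1,4-dien-1-yl]-6-oxaspiro[3.4]octane-1,7-dione | O=C1CC[C@]12CC(=O)O[C@@H]2/C=C(\C)CC=C | intermediate
17 | (2R,4R,5R)-2-hydroxy-5-[(1E)-2-methylpenta-1,4-dien-1-yl]-6-oxaspiro[3.4]octane-1,7-dione | O[C@H]1C(=O)[C@@]2(CC(=O)O[C@@H]2/C=C(\C)CC=C)C1 | intermediate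
18 | (2R,4R,5R)-5-[(1E)-2-methylpenta-1,4-dien-1-yl]-2-[(triethylsilyl)oxy]-6-oxaspiro[3.4]octane-1,7-dione | CC[Si](CC)(CC)O[C@H]1C(=O)[C@@]2(CC(=O)O[C@@H]2/C=C(\C)CC=C)C1 | intermediate
19 | acetylene | C#C | starting material
20 | (1R,5R,9R)-1-[(1E)-2-methylpenta-1,4-dien-1-yl]-9-[(triethylsilyl)oxy]-2-oxaspiro[4.5]dec-7-ene-3,6-dione | CC[Si](CC)(CC)O[C@H]1C=CC(=O)[C@@]2(CC(=O)O[C@@H]2/C=C(\C)CC=C)C1 | intermediate
21 | (1R,5R,9R)-9-hydroxy-1-[(1E)-2-methylpenta-1,4-dien-1-yl]-2-oxaspiro[4.5]dec-7-ene-3,6-dione | O[C@H]1C=CC(=O)[C@@]2(CC(=O)O[C@@H]2/C=C(\C)CC=C)C1 | intermediate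
22 | (1R,5R,9S)-1-[(1E)-2-methylpenta-1,4-dien-1-yl]-3,6-dioxo-2-oxaspiro[4.5]dec-7-en-9-yl acetate | CC(=O)O[C@@H]1C=CC(=O)[C@@]2(CC(=O)O[C@@H]2/C=C(\C)CC=C)C1 | intermediate
23 | 2-methylbut-3-en-2-ol | C=CC(C)(C)O | starting material
24 | (1R,5R,9S)-1-[(1E,4E)-6-hydroxy-2,6-dimethylhepta-1,4-dien-1-yl]-3,6-dioxo-2-oxaspiro[4.5]dec-7-en-9-yl acetate | CC(=O)O[C@@H]1C=CC(=O)[C@@]2(CC(=O)O[C@@H]2/C=C(\C)C/C=C/C(C)(C)O)C1 | target

**Step count.** Total: 12 steps. Longest linear sequence: 11 steps (steps 1, 2 and 4 to 12; step 3 is a one-step branch).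

**Steps most likely to fail**

Step 9 (Proposed new method). Acetylene may oligomerise or insert twice at nickel faster than it undergoes the 1:1 insertion, and zerovalent nickel may ionise the allylic lactone. The fallback sets out from 18 and builds the same two bonds one after the other with known chemistry. HC≡CMgBr (THF, −78 °C) should add to the cyclobutanone carbonyl to give the ethynyl carbinol F1 (this makes the C6–C7 bond). HF·pyridine then frees the 1,2-diol F2, and glycol cleavage with Pb(OAc)4 opens the four-membered ring to the ynone aldehyde F3. NaI in AcOH should add HI across the ynone to give the (Z)-β-iodo enone F4. An intramolecular Nozaki–Hiyama–Kishi reaction (CrCl2, NiCl2 cat., DMF) then closes ring A by forming the C8–C9 bond. Selectivity at C9 is not expected to be high, but both epimers are usable. The (9R) alcohol is 21, where the fallback comes back to the route. The (9S) alcohol F5 needs only Ac2O and pyridine to reach 22.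

Step 6. The hindered, thermally generated ketene may dimerise or add the enol ether too slowly and with poor facial control, and the strained enone may not survive the one-flask elimination. The fallback sets out from 9 and changes the reactive intermediate from a neutral ketene to a cationic keteniminium ion. Coupling of 9 with pyrrolidine (EDC·HCl, HOBt) should give the pyrrolidine amide F6. Tf2O and 2,4,6-collidine (CH2Cl2, −30 °C) convert it into the keteniminium triflate F7, which should add ethyl vinyl ether 10 at low temperature in a [2+2] cycloaddition to give the cyclobutaniminium triflate F8. Aqueous NaHCO3 hydrolyses F8 to 13, where the fallback comes back to the route. Isolated 13 is then eliminated with DBU to 14 as in the last stage of step 6.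

Step 8. The strained cyclobutanone enolate may self-condense or ring-open before it is oxidised, and silylation in the same flask may be incomplete. The fallback avoids the enolate and sets out from 15, obtained by stopping step 7 before the acidic work-up. Rubottom oxidation with dimethyldioxirane (acetone/CH2Cl2, −78 °C) should epoxidise the electron-rich silyl enol ether in preference to the side-chain alkenes, on the same less hindered face. Silyl migration then gives the 2-silyloxy ketone F9. AcOH in THF/H2O removes the labile silyl group to give 17, where the fallback comes back to the route, and Et3SiCl with imidazole gives 18.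

**Further compounds**

F1 | step 9 | (2R,4R,5R)-1-ethynyl-1-hydroxy-5-[(1E)-2-methylpenta-1,4-dien-1-yl]-2-[(triethylsilyl)oxy]-6-oxaspiro[3.4]octan-7-one (both C1 epimers) | CC[Si](CC)(CC)O[C@H]1C(O)(C#C)[C@@]2(CC(=O)O[C@@H]2/C=C(\C)CC=C)C1
F2 | step 9 | (2R,4R,5R)-1-ethynyl-1,2-dihydroxy-5-[(1E)-2-methylpenta-1,4-dien-1-yl]-6-oxaspiro[3.4]octan-7-one (both C1 epimers) | O[C@H]1C(O)(C#C)[C@@]2(CC(=O)O[C@@H]2/C=C(\C)CC=C)C1
F3 | step 9 | 2-[(2R,3R)-2-[(1E)-2-methylpenta-1,4-dien-1-yl]-5-oxo-3-(prop-2-ynoyl)oxolan-3-yl]acetaldehyde | C#CC(=O)[C@]1(CC=O)CC(=O)O[C@@H]1/C=C(\C)CC=C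
F4 | step 9 | 2-[(2R,3R)-3-[(2Z)-3-iodoprop-2-enoyl]-2-[(1E)-2-methylpenta-1,4-dien-1-yl]-5-oxooxolan-3-yl]acetaldehyde | I/C=C\C(=O)[C@]1(CC=O)CC(=O)O[C@@H]1/C=C(\C)CC=C
F5 | step 9 | (1R,5R,9S)-9-hydroxy-1-[(1E)-2-methylpenta-1,4-dien-1-yl]-2-oxaspiro[4.5]dec-7-ene-3,6-dione | O[C@@H]1C=CC(=O)[C@@]2(CC(=O)O[C@@H]2/C=C(\C)CC=C)C1
F6 | step 6 | (4S,5R)-5-[(1E)-2-methylpenta-1,4-dien-1-yl]-4-(pyrrolidine-1-carbonyl)oxolan-2-one | O=C(N1CCCC1)[C@H]1CC(=O)O[C@@H]1/C=C(\C)CC=C
F7 | step 6 | 1-{[(2R)-2-[(1E)-2-methylpenta-1,4-dien-1-yl]-5-oxooxolan-3-ylidene]methylidene}pyrrolidin-1-ium trifluoromethanesulfonate | C(=C1CC(=O)O[C@@H]1/C=C(\C)CC=C)=[N+]1CCCC1.[O-]S(=O)(=O)C(F)(F)F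
F8 | step 6 | 1-[(5R)-3-ethoxy-5-[(1E)-2-methylpenta-1,4-dien-1-yl]-7-oxo-6-oxaspiro[3.4]octan-1-ylidene]pyrrolidin-1-ium trifluoromethanesulfonate (spiro centre as in 13) | [N+]1(CCCC1)=C1CC(OCC)[C@]12CC(=O)O[C@@H]2/C=C(\C)CC=C.[O-]S(=O)(=O)C(F)(F)F
F9 | step 8 | (2R,4R,5R)-2-{[dimethyl(phenyl)silyl]oxy}-5-[(1E)-2-methylpenta-1,4-dien-1-yl]-6-oxaspiro[3.4]octane-1,7-dione | C[Si](C)(c3ccccc3)O[C@H]1C(=O)[C@@]2(CC(=O)O[C@@H]2/C=C(\C)CC=C)C1
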